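| flask | D | G | remark | time |
|---|---|---|---|---|
| amber | 0.081 M | 5.2 mM | run made earlier |  |
| red | 0.081 M | 7.5 mM | run made earlier |  |
| Friday's | 0.081 M | 4.1 mM |  | 12 h |
| Monday's | 0.081 M | 8.0 mM |  | 12 h |

| run | time / h | X / % | D / % |
|---|---|---|---|
| amber | 0.833 | 76.9 | 26.1 |
| amber | 2.00 | 95.0 | 6.0 |
| amber | 4.00 | 96.7 | 1.9 |
| amber | 6.00 | 99.2 | 0 |
| amber | 8.00 | 99.7 | 0 |
| red | 0.833 | 82.9 | 16.9 |
| red | 2.00 | 93.2 | 2.7 |
| red | 4.00 | 99.0 | 2.1 |
| red | 6.00 | 97.6 | 0.7 |
| red | 8.00 | 100.4 | 1.0 |

(each reading ± 1 percentage point)

- the average divides the monomer in chains by the number of chains begun, living and dead together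
- the earlier runs do not show the number of chains; that part of a forecast is a guess

- which of the two ends with the longer chains by the average number of monomer units in a chain (chains begun, living or dead) ("neither" if they lie within 10%) (Friday's / Monday's / neither)
- average number of monomer units in a chain (chains begun, living or dead) at the end, Friday's
- average number of monomer units in a chain (chains begun, living or dead) at the end, Monday's

At early times the amber run loses D fast: 26.1% of the charge is left at 0.833 h, an opening logarithmic slope of 1.61 h⁻¹, and on that slope the curves of D and X cross near 0.431 h. From 2.00 h to 4.00 h the slope is 0.575 h⁻¹, about a third of the opening one, though these readings carry a scatter of 1 percentage point. So the knee lies near 2.00 h. Beyond it, X runs into a level near the whole charge, with 99.7% in the amber run and 100.4% in the red run at 8.00 h.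

That level tells us how much D is spent, but not how many chains share it. We therefore divide the rate at which D goes by the rate at which chains begin, so that time drops out: the mean length is D spent over chains begun. If G is the initiator, one G spent beginning one chain, and D is spent to the level, the length is D charged over G charged, divided by the fraction of G spent. In Friday's flask, D charged over G charged is 19.8; we call this the charge length. In Monday's flask it is 10.1, so Friday's charge length is about twice Monday's. The earlier runs do not show the fraction of G spent, but a fraction below one lengthens the chains, so we expect lengths above these.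

The forecast, “Assuming one chain per G”, gives 19.6 for Friday's and 10.1 for Monday's and names Friday's as longer. We differ from it in expecting lengths above the charge lengths.

The flask gives 34.1 for Friday's and 22.8 for Monday's, so Friday's ends longer, as forecast, and both lengths stand above the forecast's.

    2 Z → J (k = 0.560 L mol⁻¹ s⁻¹)
    D + G → Z + X (k = 0.00350 L mol⁻¹ s⁻¹)
    D + Z → X + Z, rate k3*[Z]*[D] (k = 0.760 L mol⁻¹ s⁻¹)

Here Z is a growing chain and J a dead pair of chains. In Friday's flask at 12.0 h, 42% of the G is left, and the charge length divided by the fraction spent gives 34.1. The neighbour, Friday's flask with 0.32 M of D, has a charge length of 78.0. With 10% of its G left, that becomes 86.7, and the simulated flask gives 86.8.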